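**Retrosynthetic overview**

1. Numbering: ring C1 (side chain), C2 (exocyclic C7), C3 (CHBr), C4, C5 (CHBr), C6 (CMe2); chain C1′–C5′ with carbinol C3′. Both C–Br bonds are made late from C–O bonds with inversion (neopentyl C5 by triflate/bromide, allylic C3 last by Appel). C3′ comes from lithiation–borylation of a C2′ boronate with the carbamate of (R)-but-3-en-2-ol.
2. Feature used: in the only ring, the neighbours C1 and C2 each carry a one-carbon branch (C1′H2 and the exocyclic methylene C7). This is the pattern left when a titanacyclopentene spanning C7–C2–C1–C1′ is protonated, so the C1–C2 bond and the ring (the single ring-forming event) come from a 2-en-8-ynoate.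
3. The enynoate is built linearly: C4–C5–C6(Me2)–C1 from D-pantolactone (C5 retained), C3–C2–C7 from a silylpropynal dithiane (C3 set by Noyori reduction), C1′–C2′ by Wittig olefination.

Key step: step 11

Assumption: the target is read as (3′S,1S,3R,5R), i.e. the C1 side chain is cis to the C3 bromine and trans to the C5 bromine; names use the ring numbering above.

**Step 1**
Reactants: 1 D-pantolactone
Product: 2 (2R)-3,3-dimethylbutane-1,2,4-triol
Conditions: LiAlH4, THF, 0 °C → reflux
Reagents that add atoms: none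
Why: Hydride reduction of a lactone to the diol (ester reduction); the carbinol centre (later C5) is not involved and keeps the configuration of D-pantolactone.

**Step 2**
Reactants: 2 (2R)-3,3-dimethylbutane-1,2,4-triol
Product: 3 [(2R,4R)-2-(4-methoxyphenyl)-5,5-dimethyl-1,3-dioxan-4-yl]methanol
Conditions: 4-MeOC6H4CH(OMe)2, camphorsulfonic acid (cat.), CH2Cl2, rt
Reagents that add atoms: 4-methoxybenzaldehyde dimethyl acetal, COC(OC)c1ccc(OC)cc1
Why: Acid-catalysed transacetalisation under thermodynamic control should favour the six-membered 5,5-dimethyl-1,3-dioxane across O5 and O1, with the acetal carbon equilibrating to the isomer that has aryl and CH2OH both equatorial, so that only the C4 hydroxyl stays free.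

**Step 3**
Reactants: 4 3-(trimethylsilyl)prop-2-ynal
Product: 5 2-[(trimethylsilyl)ethynyl]-1,3-dithiane
Conditions: HS(CH2)3SH, BF3·OEt2, CH2Cl2, −20 → 0 °C
Reagents that add atoms: propane-1,3-dithiol, SCCCS
Why: Lewis acid promoted dithioacetalisation of an aldehyde, in which carbonyl activation at low temperature should favour 1,2-addition over conjugate addition to the silyl-capped ynal.

**Step 4**
Reactants: 3 [(2R,4R)-2-(4-methoxyphenyl)-5,5-dimethyl-1,3-dioxan-4-yl]methanol, 5 2-[(trimethylsilyl)ethynyl]-1,3-dithiane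
Product: 8 2-{[(2R,4S)-2-(4-methoxyphenyl)-5,5-dimethyl-1,3-dioxan-4-yl]methyl}-2-[(trimethylsilyl)ethynyl]-1,3-dithiane, via primary triflate 6 (not isolated), via lithiated alkynyl dithiane 7 (not isolated)
Conditions: 3: n-BuLi, Et2O, −78 °C, then Tf2O; 5: n-BuLi, THF, −78 °C; combined, −78 → −20 °C
Reagents that add atoms: none
Why: Corey–Seebach alkylation, in which the dithianyl anion displaces the primary triflate at C4 (SN2) and should react at the dithiane carbon because the silyl group shields the allenic terminus; no stereocentre is formed and C5 is untouched (its descriptor changes only through priorities).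

**Step 5**
Reactants: 8 alkylated dithiane
Product: 9 1-[(2R,4S)-2-(4-methoxyphenyl)-5,5-dimethyl-1,3-dioxan-4-yl]-4-(trimethylsilyl)but-3-yn-2-one
Conditions: MeI, CaCO3, MeCN/H2O (9:1), 45 °C
Reagents that add atoms: water, O
Why: S-Methylation and hydrolysis of the dithioacetal under CaCO3-buffered, near-neutral conditions should unmask the C3 ketone without opening the acid-labile acetal or eliminating the β-alkoxy group.

**Step 6**
Reactants: 9 ynone
Product: 10 (2S)-1-[(2R,4S)-2-(4-methoxyphenyl)-5,5-dimethyl-1,3-dioxan-4-yl]-4-(trimethylsilyl)but-3-yn-2-ol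
Conditions: Ru[(S,S)-TsNCH(Ph)CH(Ph)NH](η6-p-cymene) (2 mol %), i-PrOH, rt
Reagents that add atoms: none
Why: Noyori asymmetric transfer hydrogenation of an alkynyl ketone, in which the (S,S) catalyst should deliver hydride to the face that gives the (S)-propargylic alcohol (alkyne in the role of the π-substituent), so C3 is set by the catalyst, anti to the C5 oxygen.

**Step 7**
Reactants: 10 propargylic alcohol
Product: 11 triethylsilyl ether of 10, {[(2S)-1-[(2R,4S)-2-(4-methoxyphenyl)-5,5-dimethyl-1,3-dioxan-4-yl]-4-(trimethylsilyl)but-3-yn-2-yl]oxy}triethylsilane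
Conditions: Et3SiCl, imidazole, DMF, 0 °C → rt
Reagents that add atoms: chlorotriethylsilane, CC[Si](Cl)(CC)CC
Why: Standard silylation of a secondary alcohol; the triethylsilyl group is chosen because fluoride later removes it together with the vinyl silicon.

**Step 8**
Reactants: 11 silyl ether acetal
Product: 12 (3S,5S)-3-[(4-methoxyphenyl)methoxy]-2,2-dimethyl-5-[(triethylsilyl)oxy]-7-(trimethylsilyl)hept-6-yn-1-ol
Conditions: i-Bu2AlH, CH2Cl2, −78 → 0 °C; aq. KNaC4H4O6 (potassium sodium tartrate)
Reagents that add atoms: none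
Why: Reductive opening of a p-methoxybenzylidene acetal, in which aluminium binds the less hindered primary oxygen O1 so that the benzyl group stays on the secondary O5 and the neopentyl alcohol at C1 is released.

**Step 9**
Reactants: 12 primary alcohol
Product: 13 (3S,5S)-3-[(4-methoxyphenyl)methoxy]-2,2-dimethyl-5-[(triethylsilyl)oxy]-7-(trimethylsilyl)hept-6-ynal
Conditions: Dess–Martin periodinane, NaHCO3, CH2Cl2, 0 °C → rt
Reagents that add atoms: none
Why: Dess–Martin oxidation of a primary alcohol to an aldehyde that cannot enolise (quaternary α-carbon C6).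

**Step 10**
Reactants: 13 aldehyde, 14 tert-butyl (triphenylphosphoranylidene)acetate
Product: 15 tert-butyl (2E,5S,7S)-5-[(4-methoxyphenyl)methoxy]-4,4-dimethyl-7-[(triethylsilyl)oxy]-9-(trimethylsilyl)non-2-en-8-ynoate
Conditions: toluene, 90 °C
Reagents that add atoms: none
Why: Wittig olefination with a stabilised ylide, which should give the (E)-enoate even with the hindered neopentyl aldehyde.

**Step 11 (key step)**
Reactants: 15 enynoate
Product: 17 tert-butyl 2-[(1S,2Z,3S,5S)-5-[(4-methoxyphenyl)methoxy]-6,6-dimethyl-3-[(triethylsilyl)oxy]-2-[(trimethylsilyl)methylidene]cyclohexyl]acetate, via bicyclic titanacyclopentene 16 (not isolated)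
Conditions: Ti(Oi-Pr)4 (1.3 equiv), i-PrMgCl (2.6 equiv), Et2O, −78 → −50 °C, then → −20 °C; sat. aq. NH4Cl
Reagents that add atoms: none
Why: Ti(Oi-Pr)4 and two equivalents of i-PrMgCl give the divalent titanium complex (i-PrO)2Ti(η2-propene), which exchanges propene for the silyl alkyne to form a titanacyclopropene; this carbometallates the tethered enoate, joining alkyne carbon C2 to the enoate β-carbon C1 and leaving titanium on C7 and C1′ in titanacycle 16, whose two Ti–C bonds are protonated on work-up. The closest known reaction type is the reductive cyclisation of 2-en-8-ynoates with this reagent, which is established for tert-butyl esters. The six-membered ring is closed by the single C1–C2 bond in a mode that is exo with respect to both π-systems, since C7 and C1′ both stay outside the ring. The only new stereocentre, C1, is set in a chair-like transition state in which the C3 silyloxy group is axial to avoid allylic 1,3-strain with the C7 silyl group and the C1–C1′ bond is held in the plane of the forming C2=C7 bond by the metallacycle, hence equatorial, which places it cis to the equatorial C5 ether and trans to the C3 oxygen; syn addition of titanium and C1 across the alkyne makes the vinylsilane Z (silicon cis to C3). The step needs facial selectivity at the enoate, which the matched anti C3/C5 configuration should secure, and chemoselectivity, which rests on the tert-butyl ester (no acylation of the vinyl–titanium bond) and on a low temperature with a silyl ether as a poor propargylic leaving group (no β-elimination to an allenyl titanium).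

**Step 12**
Reactants: 17 vinylsilane
Product: 18 tert-butyl 2-[(1S,3S,5S)-3-hydroxy-5-[(4-methoxyphenyl)methoxy]-6,6-dimethyl-2-methylidenecyclohexyl]acetate
Conditions: n-Bu4NF, THF, 0 → 50 °C
Reagents that add atoms: none
Why: Fluoride cleaves the C3 silyl ether, and the alkoxide, which is cis to the C7 silyl group, should trigger a 1,4 carbon-to-oxygen silyl shift (Brook rearrangement) with protonation at C7 and loss of the O-silyl group, leaving the exocyclic methylene while the benzyl ether and tert-butyl ester survive.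

**Step 13**
Reactants: 18 allylic alcohol
Product: 19 tert-butyl 2-[(1S,3S,5S)-3-[(tert-butyldimethylsilyl)oxy]-5-[(4-methoxyphenyl)methoxy]-6,6-dimethyl-2-methylidenecyclohexyl]acetate
Conditions: t-BuMe2SiOTf, 2,6-lutidine, CH2Cl2, −78 → 0 °C
Reagents that add atoms: tert-butyldimethylsilyl trifluoromethanesulfonate, CC(C)(C)[Si](C)(C)OS(=O)(=O)C(F)(F)F
Why: Silylation of the hindered axial allylic alcohol with a silyl triflate gives a C3 protecting group that is orthogonal to the C5 benzyl ether and robust to the organometallic steps ahead.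

**Step 14**
Reactants: 19 tert-butyl ester
Product: 20 2-[(1S,3S,5S)-3-[(tert-butyldimethylsilyl)oxy]-5-[(4-methoxyphenyl)methoxy]-6,6-dimethyl-2-methylidenecyclohexyl]ethan-1-ol
Conditions: LiAlH4, THF, 0 °C → rt
Reagents that add atoms: none
Why: Hydride reduction of the ester to the primary alcohol at C2′; ethers and the alkene are inert.

**Step 15**
Reactants: 20 primary alcohol
Product: 21 (1S,3S,5S)-1-(2-iodoethyl)-3-[(tert-butyldimethylsilyl)oxy]-5-[(4-methoxyphenyl)methoxy]-6,6-dimethyl-2-methylidenecyclohexane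
Conditions: I2, PPh3, imidazole, CH2Cl2, 0 °C → rt
Reagents that add atoms: iodine, II
Why: Appel-type iodination of a primary alcohol through its alkoxyphosphonium ion (SN2 at C2′).

**Step 16**
Reactants: 21 primary iodide
Product: 23 2-{2-[(1S,3S,5S)-3-[(tert-butyldimethylsilyl)oxy]-5-[(4-methoxyphenyl)methoxy]-6,6-dimethyl-2-methylidenecyclohexyl]ethyl}-4,4,5,5-tetramethyl-1,3,2-dioxaborolane, via primary alkyllithium 22 (not isolated)
Conditions: t-BuLi (2.1 equiv), Et2O/pentane, −78 °C; then i-PrOBpin, −78 °C → rt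
Reagents that add atoms: 2-isopropoxy-4,4,5,5-tetramethyl-1,3,2-dioxaborolane, CC(C)OB1OC(C)(C)C(C)(C)O1
Why: Iodine–lithium exchange of a primary iodide followed by trapping with a borate ester gives the pinacol boronic ester at C2′ (the alkyllithium has no favourable ring closure onto the exocyclic alkene).

**Step 17**
Reactants: 23 boronic ester
Product: 24 2-{2-[(1S,3S,5S)-3-[(tert-butyldimethylsilyl)oxy]-5-hydroxy-6,6-dimethyl-2-methylidenecyclohexyl]ethyl}-4,4,5,5-tetramethyl-1,3,2-dioxaborolane
Conditions: DDQ, CH2Cl2/pH 7 buffer, 0 °C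
Reagents that add atoms: none
Why: Oxidative cleavage of the p-methoxybenzyl ether by DDQ frees the C5 hydroxyl alone; the silyl ether, boronic ester and isolated alkene are not oxidised.

**Step 18**
Reactants: 24 C5 alcohol
Product: 26 2-{2-[(1R,3S,5R)-5-bromo-3-[(tert-butyldimethylsilyl)oxy]-6,6-dimethyl-2-methylidenecyclohexyl]ethyl}-4,4,5,5-tetramethyl-1,3,2-dioxaborolane (C1 unchanged, descriptor changes by priority), via C5 triflate 25 (not isolated)
Conditions: Tf2O, pyridine, CH2Cl2, −40 °C; then n-Bu4NBr, toluene, −40 °C → rt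
Reagents that add atoms: tetrabutylammonium bromide, CCCC[N+](CCCC)(CCCC)CCCC.[Br-]
Why: Triflation and SN2 displacement by a soluble bromide should invert C5 (oxygen cis to the side chain becomes bromine trans to it); the cold, weakly ionising medium is meant to hold back ionisation of the neopentyl triflate, and the displacement can pass through the flipped chair in which the triflate is axial and bromide enters equatorially, away from the C3 silyloxy group.

**Step 19**
Reactants: 27 (R)-but-3-en-2-ol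
Product: 28 (2R)-but-3-en-2-yl N,N-di(propan-2-yl)carbamate
Conditions: i-Pr2NC(O)Cl, Et3N, toluene, reflux
Reagents that add atoms: N,N-diisopropylcarbamoyl chloride, CC(C)N(C(C)C)C(=O)Cl
Why: O-Carbamoylation of a secondary alcohol; the stereocentre is not touched.

**Step 20**
Reactants: 26 bromo boronic ester, 28 (2R)-but-3-en-2-yl N,N-di(propan-2-yl)carbamate
Product: 32 (3S)-5-[(1R,3S,5R)-5-bromo-3-[(tert-butyldimethylsilyl)oxy]-6,6-dimethyl-2-methylidenecyclohexyl]-3-methylpent-1-en-3-ol, via lithiated carbamate 29 (not isolated), via lithium boronate complex 30 (not isolated), via tertiary allylic boronic ester 31 (not isolated)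
Conditions: 28: s-BuLi, TMEDA, Et2O, −78 °C; then 26, −78 °C → rt; then NaOH, H2O2, THF/H2O, 0 °C
Reagents that add atoms: hydrogen peroxide, OO
Why: Lithiation–borylation of a secondary allylic carbamate, in which deprotonation and borylation at the carbamate carbon proceed with retention, the 1,2-shift of the C2′ alkyl group from boron expels the carbamate with inversion at carbon, and oxidation of the C–B bond proceeds with retention, so the C2′ chain formally takes the place of the carbinol hydrogen and the (R)-carbamate should give (S)-C3′.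

**Step 21**
Reactants: 32 silyl ether
Product: 33 (3S)-5-[(1R,3S,5R)-5-bromo-3-hydroxy-6,6-dimethyl-2-methylidenecyclohexyl]-3-methylpent-1-en-3-ol
Conditions: HF·pyridine, pyridine, THF, 0 °C → rt
Reagents that add atoms: none
Why: Fluoride-mediated cleavage of the secondary silyl ether under buffered, non-basic conditions, chosen so that the C5 bromide is not eliminated and the tertiary allylic alcohol is not ionised.

**Step 22**
Reactants: 33 diol
Product: 34 (3S)-5-[(1S,3R,5R)-3,5-dibromo-6,6-dimethyl-2-methylidenecyclohexyl]-3-methylpent-1-en-3-ol (target)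
Conditions: CBr4, PPh3, CH2Cl2, −20 → 0 °C
Reagents that add atoms: carbon tetrabromide, BrC(Br)(Br)Br
Why: Appel bromination, in which bromide should displace the axial allylic C3 alkoxyphosphonium group from the equatorial side with inversion, giving the bromide cis to the side chain; at low temperature with a slight excess of reagent the secondary allylic hydroxyl should react before the hindered tertiary one, and direct SN2 should outrun SN2′ attack at C7.

**Compound list**

1 | D-pantolactone, (3R)-3-hydroxy-4,4-dimethyloxolan-2-one | CC1(C)COC(=O)[C@@H]1O | starting material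
2 | (2R)-3,3-dimethylbutane-1,2,4-triol | OC[C@H](O)C(C)(C)CO | intermediate
3 | [(2R,4R)-2-(4-methoxyphenyl)-5,5-dimethyl-1,3-dioxan-4-yl]methanol | OC[C@@H]1O[C@H](c2ccc(OC)cc2)OCC1(C)C | intermediate
4 | 3-(trimethylsilyl)prop-2-ynal | C[Si](C)(C)C#CC=O | starting material
5 | 2-[(trimethylsilyl)ethynyl]-1,3-dithiane | C[Si](C)(C)C#CC1SCCCS1 | intermediate
6 | [(2R,4R)-2-(4-methoxyphenyl)-5,5-dimethyl-1,3-dioxan-4-yl]methyl trifluoromethanesulfonate | O=S(=O)(OC[C@@H]1O[C@H](c2ccc(OC)cc2)OCC1(C)C)C(F)(F)F | intermediate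
7 | 2-lithio-2-[(trimethylsilyl)ethynyl]-1,3-dithiane | [Li]C1(C#C[Si](C)(C)C)SCCCS1 | intermediate
8 | 2-{[(2R,4S)-2-(4-methoxyphenyl)-5,5-dimethyl-1,3-dioxan-4-yl]methyl}-2-[(trimethylsilyl)ethynyl]-1,3-dithiane | C[Si](C)(C)C#CC1(C[C@@H]2O[C@H](c3ccc(OC)cc3)OCC2(C)C)SCCCS1 | intermediate
9 | 1-[(2R,4S)-2-(4-methoxyphenyl)-5,5-dimethyl-1,3-dioxan-4-yl]-4-(trimethylsilyl)but-3-yn-2-one | C[Si](C)(C)C#CC(=O)C[C@@H]1O[C@H](c2ccc(OC)cc2)OCC1(C)C | intermediate
10 | (2S)-1-[(2R,4S)-2-(4-methoxyphenyl)-5,5-dimethyl-1,3-dioxan-4-yl]-4-(trimethylsilyl)but-3-yn-2-ol | O[C@H](C#C[Si](C)(C)C)C[C@@H]1O[C@H](c2ccc(OC)cc2)OCC1(C)C | intermediate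
11 | triethylsilyl ether of 10 | CC[Si](CC)(CC)O[C@H](C#C[Si](C)(C)C)C[C@@H]1O[C@H](c2ccc(OC)cc2)OCC1(C)C | intermediate
12 | (3S,5S)-3-[(4-methoxyphenyl)methoxy]-2,2-dimethyl-5-[(triethylsilyl)oxy]-7-(trimethylsilyl)hept-6-yn-1-ol | OCC(C)(C)[C@@H](OCc1ccc(OC)cc1)C[C@H](O[Si](CC)(CC)CC)C#C[Si](C)(C)C | intermediate
13 | (3S,5S)-3-[(4-methoxyphenyl)methoxy]-2,2-dimethyl-5-[(triethylsilyl)oxy]-7-(trimethylsilyl)hept-6-ynal | O=CC(C)(C)[C@@H](OCc1ccc(OC)cc1)C[C@H](O[Si](CC)(CC)CC)C#C[Si](C)(C)C | intermediate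
14 | tert-butyl (triphenylphosphoranylidene)acetate | CC(C)(C)OC(=O)C=P(c1ccccc1)(c1ccccc1)c1ccccc1 | starting material
15 | tert-butyl (2E,5S,7S)-5-[(4-methoxyphenyl)methoxy]-4,4-dimethyl-7-[(triethylsilyl)oxy]-9-(trimethylsilyl)non-2-en-8-ynoate | CC(C)(C)OC(=O)/C=C/C(C)(C)[C@@H](OCc1ccc(OC)cc1)C[C@H](O[Si](CC)(CC)CC)C#C[Si](C)(C)C | intermediate
16 | bicyclic titanacyclopentene, Ti(Oi-Pr)2 bonded to C7 and C1′ of the cyclised skeleton | CC(C)O[Ti]1(OC(C)C)C([Si](C)(C)C)=C2[C@@H](O[Si](CC)(CC)CC)C[C@H](OCc3ccc(OC)cc3)C(C)(C)[C@@H]2C1C(=O)OC(C)(C)C | intermediate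
17 | tert-butyl 2-[(1S,2Z,3S,5S)-5-[(4-methoxyphenyl)methoxy]-6,6-dimethyl-3-[(triethylsilyl)oxy]-2-[(trimethylsilyl)methylidene]cyclohexyl]acetate | CC(C)(C)OC(=O)C[C@@H]1/C(=C/[Si](C)(C)C)[C@@H](O[Si](CC)(CC)CC)C[C@H](OCc2ccc(OC)cc2)C1(C)C | intermediate
18 | tert-butyl 2-[(1S,3S,5S)-3-hydroxy-5-[(4-methoxyphenyl)methoxy]-6,6-dimethyl-2-methylidenecyclohexyl]acetate | CC(C)(C)OC(=O)C[C@@H]1C(=C)[C@@H](O)C[C@H](OCc2ccc(OC)cc2)C1(C)C | intermediate
19 | tert-butyl 2-[(1S,3S,5S)-3-[(tert-butyldimethylsilyl)oxy]-5-[(4-methoxyphenyl)methoxy]-6,6-dimethyl-2-methylidenecyclohexyl]acetate | CC(C)(C)OC(=O)C[C@@H]1C(=C)[C@@H](O[Si](C)(C)C(C)(C)C)C[C@H](OCc2ccc(OC)cc2)C1(C)C | intermediate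
20 | 2-[(1S,3S,5S)-3-[(tert-butyldimethylsilyl)oxy]-5-[(4-methoxyphenyl)methoxy]-6,6-dimethyl-2-methylidenecyclohexyl]ethan-1-ol | OCC[C@@H]1C(=C)[C@@H](O[Si](C)(C)C(C)(C)C)C[C@H](OCc2ccc(OC)cc2)C1(C)C | intermediate
21 | (1S,3S,5S)-1-(2-iodoethyl)-3-[(tert-butyldimethylsilyl)oxy]-5-[(4-methoxyphenyl)methoxy]-6,6-dimethyl-2-methylidenecyclohexane | ICC[C@@H]1C(=C)[C@@H](O[Si](C)(C)C(C)(C)C)C[C@H](OCc2ccc(OC)cc2)C1(C)C | intermediate
22 | 2-lithioethyl analogue of 21 | [Li]CC[C@@H]1C(=C)[C@@H](O[Si](C)(C)C(C)(C)C)C[C@H](OCc2ccc(OC)cc2)C1(C)C | intermediate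
23 | 2-{2-[(1S,3S,5S)-3-[(tert-butyldimethylsilyl)oxy]-5-[(4-methoxyphenyl)methoxy]-6,6-dimethyl-2-methylidenecyclohexyl]ethyl}-4,4,5,5-tetramethyl-1,3,2-dioxaborolane | CC1(C)OB(CC[C@@H]2C(=C)[C@@H](O[Si](C)(C)C(C)(C)C)C[C@H](OCc3ccc(OC)cc3)C2(C)C)OC1(C)C | intermediate
24 | 2-{2-[(1S,3S,5S)-3-[(tert-butyldimethylsilyl)oxy]-5-hydroxy-6,6-dimethyl-2-methylidenecyclohexyl]ethyl}-4,4,5,5-tetramethyl-1,3,2-dioxaborolane | CC1(C)OB(CC[C@@H]2C(=C)[C@@H](O[Si](C)(C)C(C)(C)C)C[C@H](O)C2(C)C)OC1(C)C | intermediate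
25 | C5 trifluoromethanesulfonate of 24 | CC1(C)OB(CC[C@@H]2C(=C)[C@@H](O[Si](C)(C)C(C)(C)C)C[C@H](OS(=O)(=O)C(F)(F)F)C2(C)C)OC1(C)C | intermediate
26 | 2-{2-[(1R,3S,5R)-5-bromo-3-[(tert-butyldimethylsilyl)oxy]-6,6-dimethyl-2-methylidenecyclohexyl]ethyl}-4,4,5,5-tetramethyl-1,3,2-dioxaborolane | CC1(C)OB(CC[C@@H]2C(=C)[C@@H](O[Si](C)(C)C(C)(C)C)C[C@@H](Br)C2(C)C)OC1(C)C | intermediate
27 | (R)-but-3-en-2-ol | C=C[C@@H](C)O | starting material
28 | (2R)-but-3-en-2-yl N,N-di(propan-2-yl)carbamate | C=C[C@@H](C)OC(=O)N(C(C)C)C(C)C | intermediate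
29 | 2-lithio derivative of 28 (lithium in place of the carbinol hydrogen) | C=C[C@@]([Li])(C)OC(=O)N(C(C)C)C(C)C | intermediate
30 | lithium boronate complex of 29 and 26 | C=C[C@@](C)(OC(=O)N(C(C)C)C(C)C)[B-]1(CC[C@@H]2C(=C)[C@@H](O[Si](C)(C)C(C)(C)C)C[C@@H](Br)C2(C)C)OC(C)(C)C(C)(C)O1.[Li+] | intermediate
31 | tertiary allylic pinacol boronic ester at C3′ | C=C[C@@](C)(B1OC(C)(C)C(C)(C)O1)CC[C@@H]2C(=C)[C@@H](O[Si](C)(C)C(C)(C)C)C[C@@H](Br)C2(C)C | intermediate
32 | (3S)-5-[(1R,3S,5R)-5-bromo-3-[(tert-butyldimethylsilyl)oxy]-6,6-dimethyl-2-methylidenecyclohexyl]-3-methylpent-1-en-3-ol | C=C[C@@](C)(O)CC[C@@H]1C(=C)[C@@H](O[Si](C)(C)C(C)(C)C)C[C@@H](Br)C1(C)C | intermediate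
33 | (3S)-5-[(1R,3S,5R)-5-bromo-3-hydroxy-6,6-dimethyl-2-methylidenecyclohexyl]-3-methylpent-1-en-3-ol | C=C[C@@](C)(O)CC[C@@H]1C(=C)[C@@H](O)C[C@@H](Br)C1(C)C | intermediate
34 | (3S)-5-[(1S,3R,5R)-3,5-dibromo-6,6-dimethyl-2-methylidenecyclohexyl]-3-methylpent-1-en-3-ol | C=C[C@@](C)(O)CC[C@@H]1C(=C)[C@H](Br)C[C@@H](Br)C1(C)C | target

**Step count and risks**

Total step count: 22 (20 on the main line, plus the dithiane in step 3 and the carbamate in step 19). Longest linear sequence: 20 steps from D-pantolactone (steps 1, 2, 4–18, 20–22).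

Steps most likely to fail:

Step 18. The neopentyl C5 triflate may ionise faster than bromide can attack, leading to 1,2-shift, ring contraction or elimination; attack may also be blocked by the syn-axial C3 silyloxy group. The fallback replaces inversion by an oxidation–reduction–retention sequence from 24 back to 26. Dess–Martin oxidation of 24 gives the C5 ketone F1. LiBH(s-Bu)3 (THF, −78 °C), which should attack the face away from the axial C3 silyloxy group, gives the C5-epimeric alcohol F2 (hydroxyl trans to the side chain). Sulfonylation with 2-(2-methoxyethoxy)ethyl 2-(chlorosulfonyl)benzoate (Et3N, DMAP, CH2Cl2) gives the chelating aryl sulfonate F3. TiBr4 (CH2Cl2, −78 °C) then binds the oligoether arm and delivers bromide to the front face, a stereoretentive substitution that should give 26.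

Step 11. The titanium–alkyne complex may lose the propargylic silyloxy group by β-elimination before it inserts the enoate, or the enoate face may be poorly discriminated. The fallback closes the ring by a radical from 15 and returns at 18. K2CO3 in MeOH at 0 °C removes the alkyne silyl group to give the terminal enynoate F4. Bu3SnH with AIBN (benzene, 80 °C, slow addition) adds a stannyl radical to the alkyne terminus, and the vinyl radical closes the ring 6-exo onto the enoate to give the stannylmethylidene cyclohexane F5; the chair with the enoate equatorial is expected to favour the same C1 configuration. HCl in MeOH at 0 °C protodestannylates C7 and removes the triethylsilyl group to give 18.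

Step 20. The lithiated allyl carbamate may be borylated at its unsubstituted terminal carbon instead of the carbamate carbon, or may lose configuration before it is trapped. The fallback builds C3′ by asymmetric epoxidation from 26 and returns at 32. Suzuki–Miyaura coupling of 26 with (E)-3-iodobut-2-en-1-ol (Pd(OAc)2, RuPhos, K3PO4, toluene/H2O, 80 °C) gives the (E)-allylic alcohol F6. Sharpless epoxidation (Ti(Oi-Pr)4, L-(+)-diethyl tartrate, t-BuOOH, CH2Cl2, −20 °C) gives the (2S,3S)-epoxy alcohol F7. I2, PPh3 and imidazole give the epoxy iodide F8. Zn dust in EtOH at reflux opens it reductively to the tertiary allylic alcohol 32, the C3′–O bond being kept.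

**Further compounds**

F1 | step 18 | C5 ketone from 24 | CC1(C)OB(CC[C@@H]2C(=C)[C@@H](O[Si](C)(C)C(C)(C)C)CC(=O)C2(C)C)OC1(C)C
F2 | step 18 | C5-epimeric alcohol (hydroxyl trans to the side chain) | CC1(C)OB(CC[C@@H]2C(=C)[C@@H](O[Si](C)(C)C(C)(C)C)C[C@@H](O)C2(C)C)OC1(C)C
F3 | step 18 | 2-{[2-(2-methoxyethoxy)ethoxy]carbonyl}benzenesulfonate of F2 | CC1(C)OB(CC[C@@H]2C(=C)[C@@H](O[Si](C)(C)C(C)(C)C)C[C@@H](OS(=O)(=O)c3ccccc3C(=O)OCCOCCOC)C2(C)C)OC1(C)C
F4 | step 11 | tert-butyl (2E,5S,7S)-5-[(4-methoxyphenyl)methoxy]-4,4-dimethyl-7-[(triethylsilyl)oxy]non-2-en-8-ynoate | CC(C)(C)OC(=O)/C=C/C(C)(C)[C@@H](OCc1ccc(OC)cc1)C[C@H](O[Si](CC)(CC)CC)C#C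
F5 | step 11 | tert-butyl 2-[(1S,3S,5S)-5-[(4-methoxyphenyl)methoxy]-6,6-dimethyl-3-[(triethylsilyl)oxy]-2-[(tributylstannyl)methylidene]cyclohexyl]acetate (alkene isomers) | CC(C)(C)OC(=O)C[C@@H]1C(=C[Sn](CCCC)(CCCC)CCCC)[C@@H](O[Si](CC)(CC)CC)C[C@H](OCc2ccc(OC)cc2)C1(C)C
F6 | step 20 | (2E)-5-[(1R,3S,5R)-5-bromo-3-[(tert-butyldimethylsilyl)oxy]-6,6-dimethyl-2-methylidenecyclohexyl]-3-methylpent-2-en-1-ol | OC/C=C(\C)CC[C@@H]1C(=C)[C@@H](O[Si](C)(C)C(C)(C)C)C[C@@H](Br)C1(C)C
F7 | step 20 | (2S,3S)-2,3-epoxy alcohol from F6 | OC[C@@H]1O[C@@]1(C)CC[C@@H]2C(=C)[C@@H](O[Si](C)(C)C(C)(C)C)C[C@@H](Br)C2(C)C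
F8 | step 20 | epoxy iodide from F7 | IC[C@@H]1O[C@@]1(C)CC[C@@H]2C(=C)[C@@H](O[Si](C)(C)C(C)(C)C)C[C@@H](Br)C2(C)C
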